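The retrosynthesis cuts, in order: (a) the ArCH2–CH= bond of the side chain (benzylic chloride plus alkenylalane); (b) the vinylic C–CH3 bond and the CH2–C≡ bond (terminal alkyne from a primary iodide); (c) C2–C3 of the 7-oxabicyclo[2.2.1]heptane; (d) the enoate C=C and the C4–O7 bond, which leads back to (R)-linalool.
Enabling feature (C1 = bridgehead with CH3, C2 = CH carrying the chain, C3 = CMe2, C4 = bridgehead CH, C5/C6 = CH2CH2 bridge, O7): with C2–C3 erased, the ring O7–C1–C6–C5–C4 remains. It is a 2,5-cis oxolane with the C1 methyl in place, i.e. furanoid linalool oxide, and it holds the C2 arm and the C3 arm on one face.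
Forward ring order: the oxolane forms first by epoxide opening, then the carbocycle C1–C6 by radical C2–C3 closure. The chain then grows by two carbons (acetylide), one carbon (methylalumination) and the arylmethyl unit.
Stereochemistry: C1 is the carbinol carbon of (R)-linalool. C4 comes from a reagent-controlled Shi epoxidation followed by invertive ring closure. C2 comes from the exo preference of the closing bicycle, and the E-alkene from syn carboalumination with retentive coupling.

Key step: step 5

Assumption: commercial (R)-(−)-linalool of high enantiomeric purity is used. Any (S)-linalool in it, like the minor epoxide face, ends as a trans-oxolane that cannot undergo step 5, so it costs material and not enantiomeric purity.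

Step 1
Reactants: 1 (R)-linalool
Product: 3 2-[(2S,5R)-5-ethenyl-5-methyloxolan-2-yl]propan-2-ol (cis-furanoid linalool oxide), via (3R,6R)-6,7-epoxylinalool 2 (not isolated)
Conditions: D-fructose-derived Shi ketone (30 mol %), Oxone (2KHSO5·KHSO4·K2SO4), K2CO3, Bu4NHSO4, aq. Na2B4O7 buffer, MeCN–CH2(OMe)2, 0 °C; extraction; then CSA (10 mol %), CH2Cl2, 0 °C to rt
Reagents that add atoms: potassium peroxymonosulfate, [K+].[O-]S(=O)(=O)OO
Why: Shi asymmetric epoxidation is selective for the electron-rich trisubstituted alkene over the vinyl group and, with the D-fructose-derived ketone, should set C6 as R under reagent control, after which acid-catalysed 5-exo-tet opening by the tertiary hydroxyl inverts that carbon and gives the oxolane with vinyl and hydroxyisopropyl groups cis (future C4), the 6-endo pyranoid by-product being removed by chromatography.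

Step 2
Reactants: 3 2-[(2S,5R)-5-ethenyl-5-methyloxolan-2-yl]propan-2-ol
Product: 5 (2R,5S)-5-(2-hydroxypropan-2-yl)-2-methyloxolane-2-carbaldehyde, via secondary ozonide 4 (not isolated)
Conditions: O3, CH2Cl2, −78 °C; then PPh3, −78 °C to rt
Reagents that add atoms: ozone, [O-][O+]=O
Why: Ozonolysis with reductive work-up cleaves the only remaining alkene, and the carbon that carries the aldehyde is fully substituted, so the linalool stereocentre cannot epimerise.

Step 3
Reactants: 5 (2R,5S)-5-(2-hydroxypropan-2-yl)-2-methyloxolane-2-carbaldehyde; 6 methyl (triphenylphosphoranylidene)acetate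
Product: 7 methyl (2E)-3-[(2R,5S)-5-(2-hydroxypropan-2-yl)-2-methyloxolan-2-yl]prop-2-enoate
Conditions: PhMe, 80 °C
Reagents that add atoms: none
Why: Wittig olefination with a stabilised ylide is E-selective, especially with an α-quaternary aldehyde, runs under neutral conditions that leave the free tertiary alcohol alone, and draws any bicyclic lactol tautomer of 5 through its open form.

Step 4
Reactants: 7 methyl (2E)-3-[(2R,5S)-5-(2-hydroxypropan-2-yl)-2-methyloxolan-2-yl]prop-2-enoate
Product: 8 methyl (2E)-3-[(2R,5S)-2-methyl-5-(prop-1-en-2-yl)oxolan-2-yl]prop-2-enoate (enoate arm and isopropenyl group cis)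
Conditions: SOCl2, pyridine, 0 °C
Reagents that add atoms: none
Why: Dehydration of the tertiary alcohol through its chlorosulfite (E2-type elimination with pyridine) should take one of the six exposed methyl hydrogens in preference to the single hindered ring C–H next to oxygen, as is usual for hydroxyisopropyl groups on oxolanes and dihydrobenzofurans, and neither stereocentre is touched.

Step 5
Reactants: 8 methyl (2E)-3-[(2R,5S)-2-methyl-5-(prop-1-en-2-yl)oxolan-2-yl]prop-2-enoate
Product: 9 methyl 2-[(1R,2S,4S)-1,3,3-trimethyl-7-oxabicyclo[2.2.1]heptan-2-yl]acetate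
Conditions: Fe(acac)3 (0.3 equiv), PhSiH3 (2.5 equiv, slow addition), degassed EtOH (0.01 M), argon, 60 °C
Reagents that add atoms: none
Why: PhSiH3 and EtOH convert Fe(acac)3 into a transient iron hydride that hands a hydrogen atom to the CH2 terminus of the electron-neutral isopropenyl group and leaves the electron-poor enoate alone, so the tertiary radical at C3 forms with Markovnikov selectivity. This nucleophilic radical adds to the electrophilic β-carbon C2 of the enoate, and the resulting ester-stabilised radical is reduced by divalent iron and protonated by ethanol, which returns trivalent iron to the cycle. The closest known reaction type is the iron-catalysed hydrogen-atom-transfer reductive coupling of 1,1-disubstituted alkenes with acrylates and crotonates (a tin-free Giese addition), which is established in both intermolecular and ring-closing form. The closure is 5-exo-trig for the ring C3–C4–O7–C1–C2 and at the same time completes the six-membered carbocycle C1–C2–C3–C4–C5–C6, whereas 6-endo attack at the α-carbon is polarity-mismatched and would leave an unstabilised radical. The only new stereocentre, C2, is controlled by the nascent bicycle: when the CH–CO2Me terminus of the E-enoate points to the open O7 side only the C2 hydrogen faces the C5–C6 bridge, whereas the other rotamer pushes the ester arm into the endo hydrogens of that bridge, so the acetate arm should end exo (2S). The step needs cyclisation to outrun hydrogen delivery to the C3 radical and intermolecular addition, which the cis-2,5 placement of both arms on the oxolane, the short C–O bonds of the tether, high dilution and slow silane addition should secure, and any trans-oxolane carried from step 1 cannot close and is removed here.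

Step 6
Reactants: 9 methyl 2-[(1R,2S,4S)-1,3,3-trimethyl-7-oxabicyclo[2.2.1]heptan-2-yl]acetate
Product: 10 2-[(1R,2S,4S)-1,3,3-trimethyl-7-oxabicyclo[2.2.1]heptan-2-yl]ethan-1-ol
Conditions: LiAlH4, Et2O, 0 °C
Reagents that add atoms: none
Why: LiAlH4 reduction of an ester to the primary alcohol is standard, and the bridged dialkyl ether is inert to it.

Step 7
Reactants: 10 2-[(1R,2S,4S)-1,3,3-trimethyl-7-oxabicyclo[2.2.1]heptan-2-yl]ethan-1-ol
Product: 11 (1R,2S,4S)-2-(2-iodoethyl)-1,3,3-trimethyl-7-oxabicyclo[2.2.1]heptane
Conditions: I2, PPh3, imidazole, CH2Cl2, 0 °C to rt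
Reagents that add atoms: iodine, II
Why: Appel-type iodination converts the unhindered primary alcohol by SN2 displacement of its alkoxyphosphonium ion, and imidazole keeps the medium non-acidic for the tertiary ether.

Step 8
Reactants: 11 (1R,2S,4S)-2-(2-iodoethyl)-1,3,3-trimethyl-7-oxabicyclo[2.2.1]heptane
Product: 12 (1R,2S,4S)-2-(but-3-yn-1-yl)-1,3,3-trimethyl-7-oxabicyclo[2.2.1]heptane
Conditions: LiC≡CH·H2NCH2CH2NH2, DMSO, rt
Reagents that add atoms: lithium acetylide–ethylenediamine complex, [Li+].[C-]#C.NCCN
Why: SN2 alkylation of lithium acetylide by a primary iodide whose β-carbon is an unbranched CH2 is standard in DMSO and gives the terminal alkyne directly.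

Step 9
Reactants: 13 methyl 3-formyl-4-hydroxybenzoate
Product: 14 methyl 3-formyl-4-[(4-methylbenzenesulfonyl)oxy]benzoate
Conditions: TsCl, Et3N, DMAP (cat.), CH2Cl2, 0 °C to rt
Reagents that add atoms: 4-methylbenzenesulfonyl chloride, Cc1ccc(S(=O)(=O)Cl)cc1
Why: Sulfonylation of the phenol gives an aryl tosylate that should not migrate to the benzylic oxygen made in the next step, resists organoalanes and zerovalent palladium at room temperature, and is cleaved under the basic conditions of the last step.

Step 10
Reactants: 14 methyl 3-formyl-4-[(4-methylbenzenesulfonyl)oxy]benzoate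
Product: 15 methyl 3-(hydroxymethyl)-4-[(4-methylbenzenesulfonyl)oxy]benzoate
Conditions: NaBH4, MeOH–THF, 0 °C
Reagents that add atoms: none
Why: NaBH4 reduces the aldehyde chemoselectively in the presence of the benzoate ester and the sulfonate.

Step 11
Reactants: 15 methyl 3-(hydroxymethyl)-4-[(4-methylbenzenesulfonyl)oxy]benzoate
Product: 16 methyl 3-(chloromethyl)-4-[(4-methylbenzenesulfonyl)oxy]benzoate
Conditions: SOCl2, CH2Cl2, 0 °C to rt
Reagents that add atoms: thionyl chloride, O=S(Cl)Cl
Why: Chlorination of a benzylic alcohol with SOCl2 runs through the chlorosulfite, and the electron-poor ring suppresses ionisation and self-alkylation, so the chloride should be storable.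

Step 12
Reactants: 12 (1R,2S,4S)-2-(but-3-yn-1-yl)-1,3,3-trimethyl-7-oxabicyclo[2.2.1]heptane; 16 methyl 3-(chloromethyl)-4-[(4-methylbenzenesulfonyl)oxy]benzoate
Product: 18 methyl 3-{(2E)-3-methyl-5-[(1R,2S,4S)-1,3,3-trimethyl-7-oxabicyclo[2.2.1]heptan-2-yl]pent-2-en-1-yl}-4-[(4-methylbenzenesulfonyl)oxy]benzoate, via (E)-alkenyldimethylalane 17 (not isolated)
Conditions: AlMe3 (3 equiv), Cp2ZrCl2 (0.25 equiv), CH2Cl2, 0 °C to rt; volatiles removed in vacuo; then 16, Pd(PPh3)4 (5 mol %), THF, rt
Reagents that add atoms: trimethylaluminium, C[Al](C)C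
Why: Zirconium-catalysed methylalumination (Negishi carboalumination) adds CH3 and Al syn across the terminal alkyne with aluminium at the terminus, and the palladium-catalysed cross-coupling of the alkenylalane with the benzylic chloride proceeds with retention, which together fix the E-trisubstituted alkene; one extra equivalent of AlMe3 allows for coordination to O7, and the excess is pumped off before coupling to limit methyl transfer.

Step 13
Reactants: 18 methyl 3-{(2E)-3-methyl-5-[(1R,2S,4S)-1,3,3-trimethyl-7-oxabicyclo[2.2.1]heptan-2-yl]pent-2-en-1-yl}-4-[(4-methylbenzenesulfonyl)oxy]benzoate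
Product: 19 4-hydroxy-3-{(2E)-3-methyl-5-[(1R,2S,4S)-1,3,3-trimethyl-7-oxabicyclo[2.2.1]heptan-2-yl]pent-2-en-1-yl}benzoic acid (CNP0422247.1)
Conditions: aq. NaOH (excess), 1,4-dioxane, 90 °C; then 1 M HCl to pH 3, 0 °C
Reagents that add atoms: sodium hydroxide, [Na+].[OH-]
Why: Alkaline hydrolysis saponifies the methyl benzoate and cleaves the S–O bond of the aryl sulfonate in one operation, the base-only medium avoids acid-induced chroman formation from the ortho-allylic phenol and opening of the tertiary ether, and the non-alcoholic cosolvent excludes alkyl tosylates that could O-alkylate the phenoxide.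

Compound list
1 | (R)-linalool, (3R)-3,7-dimethylocta-1,6-dien-3-ol | C=C[C@](C)(O)CCC=C(C)C | starting material
2 | (3R,6R)-6,7-epoxylinalool, (3R)-5-[(2R)-3,3-dimethyloxiran-2-yl]-3-methylpent-1-en-3-ol | C=C[C@](C)(O)CC[C@H]1OC1(C)C | intermediate (not isolated)
3 | 2-[(2S,5R)-5-ethenyl-5-methyloxolan-2-yl]propan-2-ol, cis-furanoid linalool oxide | C=C[C@@]1(C)CC[C@@H](C(C)(C)O)O1 | intermediate
4 | 2-[(2S,5R)-5-methyl-5-(1,2,4-trioxolan-3-yl)oxolan-2-yl]propan-2-ol, secondary ozonide, epimers at the trioxolane carbon | O1OC(OC1)[C@@]2(C)CC[C@@H](C(C)(C)O)O2 | intermediate (not isolated)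
5 | (2R,5S)-5-(2-hydroxypropan-2-yl)-2-methyloxolane-2-carbaldehyde | O=C[C@@]1(C)CC[C@@H](C(C)(C)O)O1 | intermediate
6 | methyl (triphenylphosphoranylidene)acetate | COC(=O)C=P(c1ccccc1)(c1ccccc1)c1ccccc1 | starting material
7 | methyl (2E)-3-[(2R,5S)-5-(2-hydroxypropan-2-yl)-2-methyloxolan-2-yl]prop-2-enoate | COC(=O)/C=C/[C@@]1(C)CC[C@@H](C(C)(C)O)O1 | intermediate
8 | methyl (2E)-3-[(2R,5S)-2-methyl-5-(prop-1-en-2-yl)oxolan-2-yl]prop-2-enoate | COC(=O)/C=C/[C@@]1(C)CC[C@@H](C(C)=C)O1 | intermediate
9 | methyl 2-[(1R,2S,4S)-1,3,3-trimethyl-7-oxabicyclo[2.2.1]heptan-2-yl]acetate (acetate arm exo, syn to O7) | COC(=O)C[C@H]1C(C)(C)[C@@H]2CC[C@@]1(C)O2 | intermediate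
10 | 2-[(1R,2S,4S)-1,3,3-trimethyl-7-oxabicyclo[2.2.1]heptan-2-yl]ethan-1-ol | OCC[C@H]1C(C)(C)[C@@H]2CC[C@@]1(C)O2 | intermediate
11 | (1R,2S,4S)-2-(2-iodoethyl)-1,3,3-trimethyl-7-oxabicyclo[2.2.1]heptane | ICC[C@H]1C(C)(C)[C@@H]2CC[C@@]1(C)O2 | intermediate
12 | (1R,2S,4S)-2-(but-3-yn-1-yl)-1,3,3-trimethyl-7-oxabicyclo[2.2.1]heptane | C#CCC[C@H]1C(C)(C)[C@@H]2CC[C@@]1(C)O2 | intermediate
13 | methyl 3-formyl-4-hydroxybenzoate | COC(=O)c1ccc(O)c(C=O)c1 | starting material
14 | methyl 3-formyl-4-[(4-methylbenzenesulfonyl)oxy]benzoate | COC(=O)c1ccc(OS(=O)(=O)c2ccc(C)cc2)c(C=O)c1 | intermediate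
15 | methyl 3-(hydroxymethyl)-4-[(4-methylbenzenesulfonyl)oxy]benzoate | COC(=O)c1ccc(OS(=O)(=O)c2ccc(C)cc2)c(CO)c1 | intermediate
16 | methyl 3-(chloromethyl)-4-[(4-methylbenzenesulfonyl)oxy]benzoate | COC(=O)c1ccc(OS(=O)(=O)c2ccc(C)cc2)c(CCl)c1 | intermediate
17 | dimethyl{(1E)-2-methyl-4-[(1R,2S,4S)-1,3,3-trimethyl-7-oxabicyclo[2.2.1]heptan-2-yl]but-1-en-1-yl}alumane | C/C(=C\[Al](C)C)CC[C@H]1C(C)(C)[C@@H]2CC[C@@]1(C)O2 | intermediate (not isolated)
18 | methyl 3-{(2E)-3-methyl-5-[(1R,2S,4S)-1,3,3-trimethyl-7-oxabicyclo[2.2.1]heptan-2-yl]pent-2-en-1-yl}-4-[(4-methylbenzenesulfonyl)oxy]benzoate | C/C(=C\Cc1cc(C(=O)OC)ccc1OS(=O)(=O)c1ccc(C)cc1)CC[C@H]1C(C)(C)[C@@H]2CC[C@@]1(C)O2 | intermediate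
19 | 4-hydroxy-3-{(2E)-3-methyl-5-[(1R,2S,4S)-1,3,3-trimethyl-7-oxabicyclo[2.2.1]heptan-2-yl]pent-2-en-1-yl}benzoic acid | C/C(=C\Cc1cc(C(=O)O)ccc1O)CC[C@H]1C(C)(C)[C@@H]2CC[C@@]1(C)O2 | target

Total step count: 13. Longest linear sequence: 10 steps from (R)-linalool (steps 1 to 8, 12 and 13). The arene branch (steps 9 to 11) is three steps and joins at step 12.

Steps most likely to fail

Step 5. The strained closure may be outrun by hydrogen delivery from the iron hydride or the silane to the C3 radical (net hydrogenation of the isopropenyl group). It may also lose to intermolecular addition, or run with poor exo/endo facial selectivity at C2. The fallback generates the same C3 radical without any hydride source, at lower temperature, and sets out from hydroxy enoate 7. Acylation with methyl chlorooxoacetate (Et3N, DMAP, CH2Cl2, 0 °C) should give the mixed methyl tert-alkyl oxalate F1. Brief treatment with one equivalent of aqueous CsOH in THF should cleave only the activated oxalate methyl ester and give the caesium oxalate F2. Visible-light photoredox oxidation (Ir[dF(CF3)ppy]2(dtbbpy)PF6, DME–DMF, H2O, blue LEDs) should then expel two molecules of CO2 and release the tertiary radical, which closes onto the enoate in the same 5-exo mode. Reduction of the ester-stabilised radical by the reduced photocatalyst and protonation bring the route back at 9, and step 4 is no longer needed.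

Step 12. Transmetalation from aluminium to palladium may be slow, methyl may be transferred in place of alkenyl, and residual organoalane may attack the benzoate ester. The fallback reverses the polarity of the two partners and sets out from 12 and 16. Alkenylalane 17, made from 12 as before, is quenched with I2 (THF, −30 °C) to give the purifiable (E)-alkenyl iodide F3. Chloride 16 is converted by Zn dust and LiCl in THF into the benzylic zinc chloride F4. Negishi coupling of the two (Pd(PPh3)4, THF, rt) should come back to the route at 18 with the alkene geometry retained.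

Step 4. The elimination may lose regiocontrol through proton loss from the ring C–H, which gives an enol ether. The tertiary centre may be captured by chloride or suffer a hydride shift from the neighbouring C–H with loss of configuration. Base may also trigger oxa-Michael closure of the cis-disposed alcohol onto the enoate. The fallback takes the enoate out of the dehydration and builds it afterwards in another way, and it sets out from 3. Dehydration of linalool oxide itself (SOCl2, pyridine, 0 °C) is an established transformation whose volatile product can be freed from isomers by distillation. It should give (2R,5S)-2-ethenyl-2-methyl-5-(prop-1-en-2-yl)oxolane F5. Cross-metathesis with excess methyl acrylate (second-generation Hoveyda–Grubbs catalyst, CH2Cl2, 40 °C) should engage the monosubstituted vinyl group and leave the 1,1-disubstituted isopropenyl group untouched. This should give the E-enoate and rejoin the route at 8, replacing steps 2 to 4.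

Further compounds
F1 | step 5 | methyl 2-{(2S,5R)-5-[(1E)-3-methoxy-3-oxoprop-1-en-1-yl]-5-methyloxolan-2-yl}propan-2-yl oxalate | COC(=O)/C=C/[C@@]1(C)CC[C@@H](C(C)(C)OC(=O)C(=O)OC)O1
F2 | step 5 | caesium 2-[(2-{(2S,5R)-5-[(1E)-3-methoxy-3-oxoprop-1-en-1-yl]-5-methyloxolan-2-yl}propan-2-yl)oxy]-2-oxoacetate | COC(=O)/C=C/[C@@]1(C)CC[C@@H](C(C)(C)OC(=O)C(=O)[O-])O1.[Cs+]
F3 | step 12 | (1R,2S,4S)-2-[(3E)-4-iodo-3-methylbut-3-en-1-yl]-1,3,3-trimethyl-7-oxabicyclo[2.2.1]heptane | C/C(=C\I)CC[C@H]1C(C)(C)[C@@H]2CC[C@@]1(C)O2
F4 | step 12 | ({5-(methoxycarbonyl)-2-[(4-methylbenzenesulfonyl)oxy]phenyl}methyl)zinc chloride | COC(=O)c1ccc(OS(=O)(=O)c2ccc(C)cc2)c(C[Zn]Cl)c1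
F5 | step 4 | (2R,5S)-2-ethenyl-2-methyl-5-(prop-1-en-2-yl)oxolane | C=C[C@@]1(C)CC[C@@H](C(C)=C)O1
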